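**Plan**
- Retrosynthesis of the target, (2S)-4'-O-methyl-8-prenylnaringenin, cuts in this order: the two MOM O–CH2 bonds on O5 and O7; the C2–C1' bond between the chromanone and the 4-methoxyphenyl ring (back to an achiral chromone and an arylboronic acid); and the C8–CH2 bond of the prenyl group, traced through a Claisen–Cope relay to the O5–CH2 bond of a 5-O-prenyl ether.
- Enabling feature: C2 of the target is the sp3 carbon β to the C4 carbonyl in the pyranone ring (ring C). One oxidation level up, in the 4H-chromen-4-one, the vinylogous ester O1–C2=C3–C4=O makes C2 a prochiral electrophile, so one conjugate arylation joins the fragments, sets the only stereocentre and brings ring C to the chromanone level.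
- Forward: both rings of the benzopyranone are present from the start (5,7-dihydroxychromone). O7 is masked, O5 is prenylated, the prenyl group is relayed from O5 via C6 to C8, O5 is masked, the aryl group is added at C2, and the two MOM groups are removed.
- Stereochemistry: the C2 centre comes from ligand control in a rhodium-catalysed asymmetric 1,4-addition (aryl to the Re face of C2 gives 2S). It is set in the penultimate step and afterwards meets only dilute acid.

Key step: step 5

Remark: the target is read as the (2S)-flavanone. Ring atoms are numbered as in chroman-4-one (O1, C2, C3, C4, C4a, C5 to C8, C8a) and "prenyl" means 3-methylbut-2-en-1-yl. 5,7-Dihydroxychromone, MOMCl, prenyl bromide and 4-methoxyphenylboronic acid are taken as commercial materials.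

**Step 1**
Reactants: 1 5,7-dihydroxy-4H-chromen-4-one; 2 chloromethyl methyl ether (MOMCl)
Product: 3 5-hydroxy-7-(methoxymethoxy)-4H-chromen-4-one
Conditions: MOMCl (1.1 equiv), K2CO3, acetone, 0 °C to rt
Reagents that add atoms: chloromethyl methyl ether, COCCl
Why: The 7-OH is the more acidic, non-chelated phenol, whereas the 5-OH is held in a hydrogen bond to the C4 carbonyl, so one equivalent of MOMCl under a weak base should give selective Williamson-type O-alkylation at O7.

**Step 2**
Reactants: 3 5-hydroxy-7-(methoxymethoxy)-4H-chromen-4-one; 4 1-bromo-3-methylbut-2-ene (prenyl bromide)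
Product: 5 7-(methoxymethoxy)-5-[(3-methylbut-2-en-1-yl)oxy]-4H-chromen-4-one
Conditions: prenyl bromide (1.3 equiv), K2CO3, DMF, 50 °C
Reagents that add atoms: 1-bromo-3-methylbut-2-ene, CC(C)=CCBr
Why: Williamson etherification of the remaining chelated 5-OH with a reactive allylic bromide, a carbonate base in a polar aprotic solvent favouring O- over C-alkylation and leaving the chromone and the MOM ether untouched.

**Step 3**
Reactants: 5 7-(methoxymethoxy)-5-[(3-methylbut-2-en-1-yl)oxy]-4H-chromen-4-one
Product: 8 5-hydroxy-7-(methoxymethoxy)-8-(3-methylbut-2-en-1-yl)-4H-chromen-4-one, via ortho-dienone 6 (not isolated), via para-dienone 7 (not isolated)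
Conditions: Eu(fod)3 (10 mol %), NaHCO3, PhCl, 85 °C
Reagents that add atoms: none
Why: Eu(fod)3 (trivalent europium; fod = 6,6,7,7,8,8,8-heptafluoro-2,2-dimethyloctane-3,5-dionate) chelates O5 and the C4 carbonyl and so accelerates an aromatic Claisen rearrangement to C6 (dienone 6, reverse-prenyl group), whose congested 1,5-diene relays by a Cope rearrangement to C8 (dienone 7, normal prenyl group) before enolization to the chelated 5-phenol, a tandem Claisen–Cope (para-Claisen) rearrangement known for 5-O-prenyl flavonoids.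

**Step 4**
Reactants: 8 5-hydroxy-7-(methoxymethoxy)-8-(3-methylbut-2-en-1-yl)-4H-chromen-4-one; 2 chloromethyl methyl ether (MOMCl)
Product: 10 5,7-bis(methoxymethoxy)-8-(3-methylbut-2-en-1-yl)-4H-chromen-4-one, via sodium phenoxide 9 (not isolated)
Conditions: NaH, DMF, 0 °C; then MOMCl, 0 °C to rt
Reagents that add atoms: chloromethyl methyl ether, COCCl
Why: Irreversible deprotonation of the chelated 5-OH with NaH followed by O-alkylation of phenoxide 9 with MOMCl; masking O5 keeps the chromone non-ionised and electrophilic for step 5 and removes the phenoxide that would promote ring-opening of the flavanone.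

**Step 5**
Reactants: 10 5,7-bis(methoxymethoxy)-8-(3-methylbut-2-en-1-yl)-4H-chromen-4-one; 11 4-methoxyphenylboronic acid
Product: 12 (2S)-5,7-bis(methoxymethoxy)-2-(4-methoxyphenyl)-8-(3-methylbut-2-en-1-yl)chroman-4-one
Conditions: [Rh(OH)(cod)]2 (1.5 mol %; cod = cycloocta-1,5-diene), (S)-6,6'-dimethoxy-2,2'-bis[bis(3,4,5-trifluorophenyl)phosphino]-1,1'-biphenyl (3.3 mol %), 11 (2 equiv), toluene/H2O 10:1, 25 °C
Reagents that add atoms: 4-methoxyphenylboronic acid, COc1ccc(B(O)O)cc1
Why: The hydroxorhodium–bisphosphine complex (monovalent rhodium) takes the aryl group from boron by transmetalation, the aryl–rhodium species binds the C2=C3 double bond of the pyranone ring and inserts it so that the aryl group goes to C2 and rhodium to the C3/O4 oxa-π-allyl enolate, and water protonates C3 and returns the rhodium hydroxide. The closest known reaction type is the Hayashi–Miyaura asymmetric 1,4-addition of arylboronic acids to chromones to give flavanones. No ring is closed: the benzopyranone bicycle is already in place and only the C2–aryl bond and one C3–H bond are formed. The new stereocentre C2 is controlled by the axially chiral (S)-bisphosphine on rhodium, whose quadrant model (the one that gives (S)-3-arylcyclohexanones from cyclohexenone with (S)-biaryl bisphosphines) exposes the Re face of C2, which corresponds to 2S. The step needs 1,4- over 1,2-addition, addition faster than protodeboronation of the electron-rich boronic acid, and a product that does not open by retro-oxa-Michael reaction; the electron-poor ligand (fast insertion at room temperature), the base-free aqueous medium and the MOM ether on O5 should secure these, while the unactivated trisubstituted prenyl olefin should not insert.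

**Step 6**
Reactants: 12 (2S)-5,7-bis(methoxymethoxy)-2-(4-methoxyphenyl)-8-(3-methylbut-2-en-1-yl)chroman-4-one
Product: 13 (2S)-5,7-dihydroxy-2-(4-methoxyphenyl)-8-(3-methylbut-2-en-1-yl)chroman-4-one
Conditions: HCl (ca. 1 M, from conc. aq. HCl), MeOH, 30 °C
Reagents that add atoms: none
Why: Acid-catalysed acetal exchange of the two aryl MOM ethers with methanol, a deprotection known for MOM-protected prenylflavanones, under which the C2 centre (no base, so no chalcone pathway), the aryl methyl ether and, at this acid strength and temperature, the prenyl olefin are expected to persist.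

**Compound list**
1 | 5,7-dihydroxy-4H-chromen-4-one (5,7-dihydroxychromone) | O=c1ccoc2cc(O)cc(O)c12 | starting material
2 | chloromethyl methyl ether (MOMCl) | COCCl | starting material
3 | 5-hydroxy-7-(methoxymethoxy)-4H-chromen-4-one | O=c1ccoc2cc(OCOC)cc(O)c12 | intermediate
4 | 1-bromo-3-methylbut-2-ene (prenyl bromide) | CC(C)=CCBr | starting material
5 | 7-(methoxymethoxy)-5-[(3-methylbut-2-en-1-yl)oxy]-4H-chromen-4-one | O=c1ccoc2cc(OCOC)cc(OCC=C(C)C)c12 | intermediate
6 | 7-(methoxymethoxy)-6-(2-methylbut-3-en-2-yl)-6H-chromene-4,5-dione (ortho-dienone, racemic at C6, not isolated) | O=C1C=COC2=C1C(=O)C(C(C)(C)C=C)C(OCOC)=C2 | intermediate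
7 | 7-(methoxymethoxy)-8-(3-methylbut-2-en-1-yl)-8H-chromene-4,5-dione (para-dienone, racemic at C8, not isolated) | O=C1C=COC2=C1C(=O)C=C(OCOC)C2CC=C(C)C | intermediate
8 | 5-hydroxy-7-(methoxymethoxy)-8-(3-methylbut-2-en-1-yl)-4H-chromen-4-one | O=c1ccoc2c(CC=C(C)C)c(OCOC)cc(O)c12 | intermediate
9 | sodium 7-(methoxymethoxy)-8-(3-methylbut-2-en-1-yl)-4-oxo-4H-chromen-5-olate (not isolated) | [Na+].[O-]c1cc(OCOC)c(CC=C(C)C)c2occc(=O)c12 | intermediate
10 | 5,7-bis(methoxymethoxy)-8-(3-methylbut-2-en-1-yl)-4H-chromen-4-one | O=c1ccoc2c(CC=C(C)C)c(OCOC)cc(OCOC)c12 | intermediate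
11 | 4-methoxyphenylboronic acid | COc1ccc(B(O)O)cc1 | starting material
12 | (2S)-5,7-bis(methoxymethoxy)-2-(4-methoxyphenyl)-8-(3-methylbut-2-en-1-yl)chroman-4-one | COc1ccc([C@@H]2CC(=O)c3c(OCOC)cc(OCOC)c(CC=C(C)C)c3O2)cc1 | intermediate
13 | (2S)-5,7-dihydroxy-2-(4-methoxyphenyl)-8-(3-methylbut-2-en-1-yl)chroman-4-one | COc1ccc([C@@H]2CC(=O)c3c(O)cc(O)c(CC=C(C)C)c3O2)cc1 | target

**Count**
Total step count: 6. Longest linear sequence: 6 steps (1 to 13).

**Steps most likely to fail**

Step 5. Carbometalation of the electron-rich 5,7-dioxygenated chromone may be slow, so that protodeboronation of the boronic acid outruns addition, or the catalyst may discriminate the two faces of C2 poorly. The fallback builds the C2–O1 bond instead of the C2–aryl bond and sets out from 10.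
- Aqueous NaOH in EtOH at reflux should open the pyranone ring (hydroxide addition at C2, then retro-Claisen loss of formate) to 1-[2-hydroxy-4,6-bis(methoxymethoxy)-3-(3-methylbut-2-en-1-yl)phenyl]ethan-1-one F1.
- Claisen–Schmidt condensation with 4-methoxybenzaldehyde (KOH, EtOH) should give the chalcone (E)-1-[2-hydroxy-4,6-bis(methoxymethoxy)-3-(3-methylbut-2-en-1-yl)phenyl]-3-(4-methoxyphenyl)prop-2-en-1-one F2.
- Oxa-Michael ring closure (NaOAc, EtOH, reflux) through the only free phenol, the one next to the prenyl group, should give racemic 5,7-bis(methoxymethoxy)-2-(4-methoxyphenyl)-8-(3-methylbut-2-en-1-yl)chroman-4-one F3.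
- Preparative chromatography on a chiral stationary phase then separates it into 12, where the route is rejoined, and (2R)-5,7-bis(methoxymethoxy)-2-(4-methoxyphenyl)-8-(3-methylbut-2-en-1-yl)chroman-4-one F4. The latter can be returned to F3 by base-mediated ring-opening and reclosure.

Step 3. The sigmatropic relay may stop after the first shift, leaving the reverse-prenyl group at C6 after enolization, or the Lewis acid may strip the MOM group. The fallback installs the prenyl group by cross-coupling and sets out from 3.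
- MOM protection of the 5-OH (MOMCl, i-Pr2NEt, DMAP, CH2Cl2, 40 °C) should give 5,7-bis(methoxymethoxy)-4H-chromen-4-one F5.
- Electrophilic iodination (NIS, DMF, rt) is expected at C8, the more accessible of the two activated positions when both O5 and O7 are alkylated, to give 8-iodo-5,7-bis(methoxymethoxy)-4H-chromen-4-one F6.
- Stille coupling with tributyl(3-methylbut-2-en-1-yl)stannane under Pd(PPh3)4 (zerovalent palladium) in DMF at 90 °C should give 10, where the route is rejoined.

Step 6. Under acid the freed 7-OH may add to the protonated prenyl olefin (closure of a dimethylchroman ring), the olefin may be hydrated, or slow ring-opening and reclosure may erode the enantiopurity. The fallback replaces the acetal protecting groups by fluoride-labile silyl ethers, sets out from 1 and rejoins the route at 13.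
- Selective silylation of the 7-OH (TBSCl, imidazole, DMF) should give 7-[(tert-butyldimethylsilyl)oxy]-5-hydroxy-4H-chromen-4-one F7.
- Mitsunobu etherification with 3-methylbut-2-en-1-ol (PPh3, DIAD, THF) should give 7-[(tert-butyldimethylsilyl)oxy]-5-[(3-methylbut-2-en-1-yl)oxy]-4H-chromen-4-one F8.
- Eu(fod)3 in PhCl at 85 °C should relay the prenyl group through the ortho-dienone 7-[(tert-butyldimethylsilyl)oxy]-6-(2-methylbut-3-en-2-yl)-6H-chromene-4,5-dione F9 and the para-dienone 7-[(tert-butyldimethylsilyl)oxy]-8-(3-methylbut-2-en-1-yl)-8H-chromene-4,5-dione F10 to 7-[(tert-butyldimethylsilyl)oxy]-5-hydroxy-8-(3-methylbut-2-en-1-yl)-4H-chromen-4-one F11.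
- Silylation of the chelated 5-OH (TBSOTf, 2,6-lutidine, CH2Cl2) should give 5,7-bis[(tert-butyldimethylsilyl)oxy]-8-(3-methylbut-2-en-1-yl)-4H-chromen-4-one F12.
- The rhodium-catalysed addition of 11 under the conditions of step 5 should give (2S)-5,7-bis[(tert-butyldimethylsilyl)oxy]-2-(4-methoxyphenyl)-8-(3-methylbut-2-en-1-yl)chroman-4-one F13.
- Et3N·3HF in THF at rt should remove both silyl groups under nearly neutral conditions to give 13.

**Further compounds**
F1 | step 5 | 1-[2-hydroxy-4,6-bis(methoxymethoxy)-3-(3-methylbut-2-en-1-yl)phenyl]ethan-1-one | CC(=O)c1c(O)c(CC=C(C)C)c(OCOC)cc1OCOC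
F2 | step 5 | (E)-1-[2-hydroxy-4,6-bis(methoxymethoxy)-3-(3-methylbut-2-en-1-yl)phenyl]-3-(4-methoxyphenyl)prop-2-en-1-one | COc1ccc(/C=C/C(=O)c2c(O)c(CC=C(C)C)c(OCOC)cc2OCOC)cc1
F3 | step 5 | racemic 5,7-bis(methoxymethoxy)-2-(4-methoxyphenyl)-8-(3-methylbut-2-en-1-yl)chroman-4-one | COc1ccc(C2CC(=O)c3c(OCOC)cc(OCOC)c(CC=C(C)C)c3O2)cc1
F4 | step 5 | (2R)-5,7-bis(methoxymethoxy)-2-(4-methoxyphenyl)-8-(3-methylbut-2-en-1-yl)chroman-4-one | COc1ccc([C@H]2CC(=O)c3c(OCOC)cc(OCOC)c(CC=C(C)C)c3O2)cc1
F5 | step 3 | 5,7-bis(methoxymethoxy)-4H-chromen-4-one | O=c1ccoc2cc(OCOC)cc(OCOC)c12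
F6 | step 3 | 8-iodo-5,7-bis(methoxymethoxy)-4H-chromen-4-one | O=c1ccoc2c(I)c(OCOC)cc(OCOC)c12
F7 | step 6 | 7-[(tert-butyldimethylsilyl)oxy]-5-hydroxy-4H-chromen-4-one | O=c1ccoc2cc(O[Si](C)(C)C(C)(C)C)cc(O)c12
F8 | step 6 | 7-[(tert-butyldimethylsilyl)oxy]-5-[(3-methylbut-2-en-1-yl)oxy]-4H-chromen-4-one | O=c1ccoc2cc(O[Si](C)(C)C(C)(C)C)cc(OCC=C(C)C)c12
F9 | step 6 | 7-[(tert-butyldimethylsilyl)oxy]-6-(2-methylbut-3-en-2-yl)-6H-chromene-4,5-dione | O=C1C=COC2=C1C(=O)C(C(C)(C)C=C)C(O[Si](C)(C)C(C)(C)C)=C2
F10 | step 6 | 7-[(tert-butyldimethylsilyl)oxy]-8-(3-methylbut-2-en-1-yl)-8H-chromene-4,5-dione | O=C1C=COC2=C1C(=O)C=C(O[Si](C)(C)C(C)(C)C)C2CC=C(C)C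
F11 | step 6 | 7-[(tert-butyldimethylsilyl)oxy]-5-hydroxy-8-(3-methylbut-2-en-1-yl)-4H-chromen-4-one | O=c1ccoc2c(CC=C(C)C)c(O[Si](C)(C)C(C)(C)C)cc(O)c12
F12 | step 6 | 5,7-bis[(tert-butyldimethylsilyl)oxy]-8-(3-methylbut-2-en-1-yl)-4H-chromen-4-one | O=c1ccoc2c(CC=C(C)C)c(O[Si](C)(C)C(C)(C)C)cc(O[Si](C)(C)C(C)(C)C)c12
F13 | step 6 | (2S)-5,7-bis[(tert-butyldimethylsilyl)oxy]-2-(4-methoxyphenyl)-8-(3-methylbut-2-en-1-yl)chroman-4-one | COc1ccc([C@@H]2CC(=O)c3c(O[Si](C)(C)C(C)(C)C)cc(O[Si](C)(C)C(C)(C)C)c(CC=C(C)C)c3O2)cc1
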